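Ring A (C1–C2–C3–C4–C5–C9, bicyclo[3.3.1]nonane locants) is read as an aroylated triketide ester and C6 of ring B as an alkyl group parked on the C2 oxygen. The core therefore unzips at C9–C1 and C5–C6 to a 2-(diacylmethylene)tetrahydropyran (O, C6, C7, C8, C1, C2). In one operation a Dieckmann closure bonds C9 to C1 on the pyran face opposite the axial C8 methyl, and iodide then relays C6 from oxygen to C5. The key step exploits the 1,3,5-tricarbonyl pattern of ring A and the C7/C8 pair, set earlier by an Ireland–Claisen rearrangement of a geranyl ester, which fixes both bridgeheads through the temporary pyran ring.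

Key step: step 11

Remark: C1 and C5 are the bridgeheads, C2/C3/C4 the enolized diketone carbons, C9 the bridging carbonyl and C8 the methyl-bearing quaternary carbon of the target.
Assumption: the (R,R)-bromoborane of step 2 is taken to deliver the (2R,3S) acid; should correlation show the opposite sense, its (S,S) antipode is used in the same step.
Remark: 11, 16, 17 and 19 are carried as mixtures at their enolizable centres, which become planar in step 11.
Remark: the catechol is carried as a 3-methylidene-3,4-dihydro-2H-1,5-benzodioxepine, in which one 2-methylidenepropane-1,3-diyl unit bridges both oxygens as a cyclic bis-allylic aryl ether.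

Step 1
Reactants: 1 geranyl acetate; 2 prenyl bromide
Product: 3 geranyl 5-methylhex-4-enoate
Conditions: LiN(i-Pr)2, THF, −78 °C; then 2, DMPU, −78 to −20 °C
Reagents that add atoms: none
Why: Alkylation of the lithium ester enolate (SN2 at the primary allylic bromide) should outrun self-condensation at low temperature; no stereocentre is formed.

Step 2
Reactants: 3 geranyl 5-methylhex-4-enoate
Product: 5 (2R,3S)-3-ethenyl-3,7-dimethyl-2-(3-methylbut-2-en-1-yl)oct-6-enoic acid, via boron ketene acetal 4 (not isolated)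
Conditions: (4R,5R)-2-bromo-4,5-diphenyl-1,3-bis(4-methylbenzenesulfonyl)-1,3,2-diazaborolidine (1.2 equiv), i-Pr2NEt, CH2Cl2, −78 °C, then −20 °C, several days; aq. work-up
Reagents that add atoms: none
Why: Enantioselective Ireland–Claisen rearrangement: the boron ketene acetal with the prenylmethyl group trans to the allyloxy oxygen should rearrange through a chair in which the (E)-geranyl terminus places methyl axial and homoprenyl equatorial, giving the 2R*,3S* pair (C7 and C8 of the target), while the C2-symmetric sulfonamide ligand on boron selects the enantiotopic face.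

Step 3
Reactants: 5 (2R,3S)-3-ethenyl-3,7-dimethyl-2-(3-methylbut-2-en-1-yl)oct-6-enoic acid
Product: 6 (2R,3S)-3-ethenyl-3,7-dimethyl-2-(3-methylbut-2-en-1-yl)oct-6-en-1-ol
Conditions: LiAlH4, Et2O, 0 °C to rt
Reagents that add atoms: none
Why: LiAlH4 reduction of the carboxylic acid to the primary alcohol should leave the isolated alkenes and both stereocentres untouched.

Step 4
Reactants: 6 (2R,3S)-3-ethenyl-3,7-dimethyl-2-(3-methylbut-2-en-1-yl)oct-6-en-1-ol
Product: 8 (2R,3S)-3-methyl-2-(3-methylbut-2-en-1-yl)-3-(4-methylpent-3-en-1-yl)pentane-1,5-diol, via bis-9-BBN adduct 7 (not isolated)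
Conditions: 9-BBN-H (2.5 equiv), THF, 0 °C to rt; then NaOH, H2O2, 0 °C
Reagents that add atoms: hydrogen peroxide, OO
Why: Anti-Markovnikov hydroboration–oxidation: the bulky dialkylborane should add only to the monosubstituted vinyl group, the trisubstituted alkenes being far slower.

Step 5
Reactants: 8 (2R,3S)-3-methyl-2-(3-methylbut-2-en-1-yl)-3-(4-methylpent-3-en-1-yl)pentane-1,5-diol
Product: 10 (4S,5R)-4-methyl-5-(3-methylbut-2-en-1-yl)-4-(4-methylpent-3-en-1-yl)oxan-2-one, via lactol 9 (not isolated)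
Conditions: TEMPO (cat.), PhI(OAc)2 (2.5 equiv), CH2Cl2, rt
Reagents that add atoms: none
Why: TEMPO-catalysed oxidative lactonization of a 1,5-diol: the oxoammonium ion should oxidize the less hindered hydroxyl (C5, next to a CH2) first, the aldehyde is trapped as lactol 9 and oxidized on to the δ-lactone.

Step 6
Reactants: 10 (4S,5R)-4-methyl-5-(3-methylbut-2-en-1-yl)-4-(4-methylpent-3-en-1-yl)oxan-2-one; 2 prenyl bromide
Product: 11 (4R,5R)-4-methyl-3,5-bis(3-methylbut-2-en-1-yl)-4-(4-methylpent-3-en-1-yl)oxan-2-one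
Conditions: LiN(i-Pr)2, THF, −78 °C; then 2, −78 to 0 °C
Reagents that add atoms: none
Why: Lactone enolate alkylation with the allylic bromide; the new centre C3 need not be controlled because it is planarized again in step 11.

Step 7
Reactants: 12 methyl 3,4-dihydroxybenzoate; 13 3-chloro-2-(chloromethyl)prop-1-ene
Product: 14 methyl 3-methylidene-3,4-dihydro-2H-1,5-benzodioxepine-7-carboxylate
Conditions: K2CO3 (2.5 equiv), DMF, 80 °C, slow addition of 13
Reagents that add atoms: none
Why: Double Williamson etherification in which the second SN2 displacement is intramolecular and closes the seven-membered 1,5-benzodioxepine ring, so one molecule of 13 masks both phenols as a cyclic bis-allylic aryl ether that should survive bases and alkylating agents, should re-close on itself if iodide opens it, and leaves at the end under neutral palladium catalysis.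

Step 8
Reactants: 15 methyl acetoacetate; 2 prenyl bromide
Product: 16 methyl 2-acetyl-5-methylhex-4-enoate
Conditions: K2CO3, acetone, reflux
Reagents that add atoms: none
Why: C-Alkylation of the β-keto ester enolate by the allylic bromide under mild carbonate conditions.

Step 9
Reactants: 16 methyl 2-acetyl-5-methylhex-4-enoate; 14 methyl 3-methylidene-3,4-dihydro-2H-1,5-benzodioxepine-7-carboxylate
Product: 17 methyl 5-(3-methylidene-3,4-dihydro-2H-1,5-benzodioxepin-7-yl)-2-(3-methylbut-2-en-1-yl)-3,5-dioxopentanoate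
Conditions: 16 (2 equiv), NaH, THF, 0 °C; n-BuLi, 0 °C; then 14, 0 °C to rt; aq. HCl
Reagents that add atoms: none
Why: γ-Acylation of a β-keto ester dianion by an aryl ester (Claisen-type condensation at the more reactive terminal carbanion); the second equivalent of dianion absorbs the acidic product.

Step 10
Reactants: 11 (4R,5R)-4-methyl-3,5-bis(3-methylbut-2-en-1-yl)-4-(4-methylpent-3-en-1-yl)oxan-2-one; 17 methyl 5-(3-methylidene-3,4-dihydro-2H-1,5-benzodioxepin-7-yl)-2-(3-methylbut-2-en-1-yl)-3,5-dioxopentanoate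
Product: 19 methyl 5-(3-methylidene-3,4-dihydro-2H-1,5-benzodioxepin-7-yl)-2-(3-methylbut-2-en-1-yl)-4-[(4R,5R)-4-methyl-3,5-bis(3-methylbut-2-en-1-yl)-4-(4-methylpent-3-en-1-yl)oxan-2-ylidene]-3,5-dioxopentanoate, via lactonium tetrafluoroborate 18 (not isolated)
Conditions: 11, Et3OBF4, CH2Cl2, rt; then sodium enolate of 17 (NaH, THF), 0 °C to rt
Reagents that add atoms: none
Why: O-Ethylation turns the lactone into a dialkoxycarbenium ion that should be attacked at carbon by the 1,3-diketone enolate, and loss of ethanol gives the push–pull alkene (condensation of lactonium salts with active methylene compounds); the ring stereocentres are not touched.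

Step 11
Reactants: 19 methyl 5-(3-methylidene-3,4-dihydro-2H-1,5-benzodioxepin-7-yl)-2-(3-methylbut-2-en-1-yl)-4-[(4R,5R)-4-methyl-3,5-bis(3-methylbut-2-en-1-yl)-4-(4-methylpent-3-en-1-yl)oxan-2-ylidene]-3,5-dioxopentanoate
Product: 22 (1S,5S,7S,8R)-4-hydroxy-8-methyl-1,5,7-tris(3-methylbut-2-en-1-yl)-3-(3-methylidene-3,4-dihydro-2H-1,5-benzodioxepine-7-carbonyl)-8-(4-methylpent-3-en-1-yl)bicyclo[3.3.1]non-3-ene-2,9-dione, via pyrano-fused dienone 20 (not isolated), via iodo trione 21 (not isolated)
Conditions: KOt-Bu (2.2 equiv), THF, 0 °C to rt; MsOH (2.2 equiv); then LiI (2 equiv), DMF, 120 °C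
Reagents that add atoms: none
Why: Proposed new method: the first equivalent of KOt-Bu rests on the acidic C5 position and the second removes the γ-hydrogen at C1 of the push–pull enol ether, whose planar dienolate attacks the C9 ester (6-(enolendo)-exo-trig Dieckmann closure of ring A, the known relative being the Claisen cyclization of polyanions of polyketo esters to acylphloroglucinols) to give the pyrano-fused dienone 20. After neutralization, iodide dealkylates the cyclic vinylogous ester at C6 (Krapcho-type SN2 cleavage) and the tethered iodide 21 alkylates C5 (6-(enolendo)-exo-tet closure of ring B, the known relatives being alkylative dearomatization–annulations of acylphloroglucinols and halide-catalysed O-to-N alkyl shifts of imidates), so LiI acts as a relay catalyst for a net O-to-C shift of C6. C1 is set in the Dieckmann event: in the half-chair dihydropyran the C7 prenyl group is equatorial, the cis C8 methyl is therefore pseudoaxial, and C9 should enter on the opposite face, trans to that methyl. C5 is set by the tether, which can reach it only from the face on which it is attached at C1. The step needs C-alkylation at C5 instead of at oxygen or at C3: O-alkylation is reopened by iodide whereas the C–C bond is not, and C3 carries the aroyl group, which makes it the hindered and less nucleophilic carbon of the triketone anion.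

Step 12
Reactants: 22 (1S,5S,7S,8R)-4-hydroxy-8-methyl-1,5,7-tris(3-methylbut-2-en-1-yl)-3-(3-methylidene-3,4-dihydro-2H-1,5-benzodioxepine-7-carbonyl)-8-(4-methylpent-3-en-1-yl)bicyclo[3.3.1]non-3-ene-2,9-dione
Product: 23 (1S,5S,7S,8R)-3-(3,4-dihydroxybenzoyl)-4-hydroxy-8-methyl-1,5,7-tris(3-methylbut-2-en-1-yl)-8-(4-methylpent-3-en-1-yl)bicyclo[3.3.1]non-3-ene-2,9-dione
Conditions: Pd(PPh3)4 (5 mol %), morpholine (10 equiv), THF, rt; dilute aq. HCl work-up
Reagents that add atoms: none
Why: Zerovalent palladium should ionize the two allylic aryl ether C–O bonds of the 2-methylidenepropane-1,3-diyl bridge one after the other and morpholine should trap both π-allyl complexes (Tsuji–Trost deallylation), which frees the catechol without acid, which the prenyl groups and the enolized triketone would not tolerate.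

Compound list
1 | geranyl acetate, (2E)-3,7-dimethylocta-2,6-dien-1-yl acetate | CC(C)=CCC/C(C)=C/COC(C)=O | starting material
2 | prenyl bromide, 1-bromo-3-methylbut-2-ene | CC(C)=CCBr | starting material
3 | geranyl 5-methylhex-4-enoate | CC(C)=CCC/C(C)=C/COC(=O)CCC=C(C)C | intermediate
4 | boron ketene acetal of 3 carrying the (4R,5R)-4,5-diphenyl-1,3-bis(4-methylbenzenesulfonyl)-1,3,2-diazaborolidin-2-yl group, prenylmethyl trans to the geranyloxy oxygen | CC(C)=CCC/C(C)=C/CO/C(OB1N(S(=O)(=O)c2ccc(C)cc2)[C@H](c2ccccc2)[C@@H](c2ccccc2)N1S(=O)(=O)c1ccc(C)cc1)=C/CC=C(C)C | intermediate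
5 | (2R,3S)-3-ethenyl-3,7-dimethyl-2-(3-methylbut-2-en-1-yl)oct-6-enoic acid | CC(C)=CCC[C@@](C)(C=C)[C@@H](CC=C(C)C)C(O)=O | intermediate
6 | (2R,3S)-3-ethenyl-3,7-dimethyl-2-(3-methylbut-2-en-1-yl)oct-6-en-1-ol | CC(C)=CCC[C@@](C)(C=C)[C@@H](CC=C(C)C)CO | intermediate
7 | bis(9-borabicyclo[3.3.1]nonan-9-yl) adduct of 6 (B-alkyl at the former vinyl terminus, B–O at the hydroxyl) | CC(C)=CCC[C@@](C)(CCB1C2CCCC1CCC2)[C@@H](CC=C(C)C)COB1C2CCCC1CCC2 | intermediate
8 | (2R,3S)-3-methyl-2-(3-methylbut-2-en-1-yl)-3-(4-methylpent-3-en-1-yl)pentane-1,5-diol | CC(C)=CCC[C@@](C)(CCO)[C@@H](CC=C(C)C)CO | intermediate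
9 | (4S,5R)-4-methyl-5-(3-methylbut-2-en-1-yl)-4-(4-methylpent-3-en-1-yl)oxan-2-ol (lactol, both anomers) | CC(C)=CCC[C@]1(C)[C@@H](CC=C(C)C)COC(O)C1 | intermediate
10 | (4S,5R)-4-methyl-5-(3-methylbut-2-en-1-yl)-4-(4-methylpent-3-en-1-yl)oxan-2-one | CC(C)=CCC[C@]1(C)[C@@H](CC=C(C)C)COC(=O)C1 | intermediate
11 | (4R,5R)-4-methyl-3,5-bis(3-methylbut-2-en-1-yl)-4-(4-methylpent-3-en-1-yl)oxan-2-one (both C3 epimers) | CC(C)=CCC[C@]1(C)[C@@H](CC=C(C)C)COC(=O)C1CC=C(C)C | intermediate
12 | methyl 3,4-dihydroxybenzoate | COC(=O)c1ccc(O)c(O)c1 | starting material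
13 | 3-chloro-2-(chloromethyl)prop-1-ene | ClCC(=C)CCl | starting material
14 | methyl 3-methylidene-3,4-dihydro-2H-1,5-benzodioxepine-7-carboxylate | COC(=O)c1ccc2OCC(=C)COc2c1 | intermediate
15 | methyl acetoacetate, methyl 3-oxobutanoate | COC(=O)CC(C)=O | starting material
16 | methyl 2-acetyl-5-methylhex-4-enoate (racemic) | COC(=O)C(CC=C(C)C)C(C)=O | intermediate
17 | methyl 5-(3-methylidene-3,4-dihydro-2H-1,5-benzodioxepin-7-yl)-2-(3-methylbut-2-en-1-yl)-3,5-dioxopentanoate (racemic at C2) | COC(=O)C(CC=C(C)C)C(=O)CC(=O)c1ccc2OCC(=C)COc2c1 | intermediate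
18 | (4R,5R)-2-ethoxy-4-methyl-3,5-bis(3-methylbut-2-en-1-yl)-4-(4-methylpent-3-en-1-yl)-3,4,5,6-tetrahydropyrylium tetrafluoroborate | CC(C)=CCC[C@]1(C)[C@@H](CC=C(C)C)C[O+]=C(OCC)C1CC=C(C)C.F[B-](F)(F)F | intermediate
19 | methyl 5-(3-methylidene-3,4-dihydro-2H-1,5-benzodioxepin-7-yl)-2-(3-methylbut-2-en-1-yl)-4-[(4R,5R)-4-methyl-3,5-bis(3-methylbut-2-en-1-yl)-4-(4-methylpent-3-en-1-yl)oxan-2-ylidene]-3,5-dioxopentanoate (mixture at pyran C3 and chain C2, alkene geometry not fixed) | CC(C)=CCC[C@]1(C)[C@@H](CC=C(C)C)COC(=C(C(=O)c2ccc3OCC(=C)COc3c2)C(=O)C(CC=C(C)C)C(=O)OC)C1CC=C(C)C | intermediate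
20 | (3R,4R,4aS)-5-hydroxy-4-methyl-3,4a,6-tris(3-methylbut-2-en-1-yl)-8-(3-methylidene-3,4-dihydro-2H-1,5-benzodioxepine-7-carbonyl)-4-(4-methylpent-3-en-1-yl)-2,3,4,4a-tetrahydro-7H-chromen-7-one | CC(C)=CCC[C@]1(C)[C@@H](CC=C(C)C)COC2=C(C(=O)c3ccc4OCC(=C)COc4c3)C(=O)C(CC=C(C)C)=C(O)[C@]12CC=C(C)C | intermediate
21 | (6S)-3,5-dihydroxy-6-[(2R,3R)-1-iodo-3,7-dimethyl-2-(3-methylbut-2-en-1-yl)oct-6-en-3-yl]-2-(3-methylidene-3,4-dihydro-2H-1,5-benzodioxepine-7-carbonyl)-4,6-bis(3-methylbut-2-en-1-yl)cyclohexa-2,4-dien-1-one | CC(C)=CCC[C@](C)([C@@H](CC=C(C)C)CI)[C@]1(CC=C(C)C)C(=O)C(C(=O)c2ccc3OCC(=C)COc3c2)=C(O)C(CC=C(C)C)=C1O | intermediate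
22 | (1S,5S,7S,8R)-4-hydroxy-8-methyl-1,5,7-tris(3-methylbut-2-en-1-yl)-3-(3-methylidene-3,4-dihydro-2H-1,5-benzodioxepine-7-carbonyl)-8-(4-methylpent-3-en-1-yl)bicyclo[3.3.1]non-3-ene-2,9-dione | CC(C)=CCC[C@]1(C)[C@@H](CC=C(C)C)C[C@]2(CC=C(C)C)C(=O)[C@@]1(CC=C(C)C)C(=O)C(C(=O)c1ccc3OCC(=C)COc3c1)=C2O | intermediate
23 | CNP0108469.1, (1S,5S,7S,8R)-3-(3,4-dihydroxybenzoyl)-4-hydroxy-8-methyl-1,5,7-tris(3-methylbut-2-en-1-yl)-8-(4-methylpent-3-en-1-yl)bicyclo[3.3.1]non-3-ene-2,9-dione | CC(C)=CCC[C@]1(C)[C@@H](CC=C(C)C)C[C@]2(CC=C(C)C)C(=O)[C@@]1(CC=C(C)C)C(=O)C(C(=O)c1ccc(O)c(O)c1)=C2O | target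

Total step count: 12. Longest linear sequence: 9 steps (steps 1 to 6, then 10, 11 and 12).

Steps most likely to fail

Step 11. The iodide-relayed transfer of C6 from oxygen to carbon may stall at the O-alkylated stage, or the tethered iodide may lose HI instead of closing the strained ring B with its endo C7 prenyl group. Insufficient facial discrimination in the Dieckmann closure is the second concern. The fallback uses known chemistry, sets out from 19 and comes back at 22. The Dieckmann condensation is run alone with KOt-Bu and the pyrano-fused dienone 20 is isolated. Its cyclic vinylogous ester is opened with bromotrimethylsilane in CH2Cl2 at low temperature in the presence of 2,6-di-tert-butyl-4-methylpyridine as proton scavenger (silyl halide dealkylation at the most basic carbonyl oxygen) to give, after aqueous work-up, the bromo trione F1. F1 is then closed in a separate intramolecular alkylative dearomatization with Cs2CO3 and catalytic n-Bu4NI in THF/DMSO, O-alkylated material being recycled through 20, to give 22.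

Step 10. Capture of the hindered dialkoxycarbenium ion at carbon may lose out to de-ethylation back to the lactone or to deprotonation to a ketene acetal. The fallback sets out from 11 and 17 and comes back at 19 by a sulfide contraction. Thionation of 11 with 2,4-bis(4-methoxyphenyl)-1,3,2,4-dithiadiphosphetane 2,4-disulfide in toluene gives the thionolactone F2. Compound 17 is brominated between its two ketones with N-bromosuccinimide at 0 °C to the bromo diketone F3. S-Alkylation of F2 by F3 followed by PPh3 and Et3N (Eschenmoser sulfide contraction) extrudes sulfur and gives 19.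

Step 5. The first oxidation may not discriminate between the two primary hydroxyls, which would divert material to the regioisomeric lactone. The fallback sets out from 6 and comes back at 10. The hydroxyl of 6 is silylated first (TBSCl, imidazole) to the silyl ether F4. Hydroboration–oxidation with 9-BBN-H then gives the mono-protected diol F5. TEMPO and PhI(OAc)2 in aqueous MeCN oxidize its only free hydroxyl to the acid F6, and n-Bu4NF removes the silyl group with lactonization to 10.

Further compounds
F1 | step 11 | (6S)-6-[(2R,3R)-1-bromo-3,7-dimethyl-2-(3-methylbut-2-en-1-yl)oct-6-en-3-yl]-3,5-dihydroxy-2-(3-methylidene-3,4-dihydro-2H-1,5-benzodioxepine-7-carbonyl)-4,6-bis(3-methylbut-2-en-1-yl)cyclohexa-2,4-dien-1-one | CC(C)=CCC[C@](C)([C@@H](CC=C(C)C)CBr)[C@]1(CC=C(C)C)C(=O)C(C(=O)c2ccc3OCC(=C)COc3c2)=C(O)C(CC=C(C)C)=C1O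
F2 | step 10 | (4R,5R)-4-methyl-3,5-bis(3-methylbut-2-en-1-yl)-4-(4-methylpent-3-en-1-yl)oxane-2-thione | CC(C)=CCC[C@]1(C)[C@@H](CC=C(C)C)COC(=S)C1CC=C(C)C
F3 | step 10 | methyl 4-bromo-5-(3-methylidene-3,4-dihydro-2H-1,5-benzodioxepin-7-yl)-2-(3-methylbut-2-en-1-yl)-3,5-dioxopentanoate | COC(=O)C(CC=C(C)C)C(=O)C(Br)C(=O)c1ccc2OCC(=C)COc2c1
F4 | step 5 | tert-butyl{[(2R,3S)-3-ethenyl-3,7-dimethyl-2-(3-methylbut-2-en-1-yl)oct-6-en-1-yl]oxy}dimethylsilane | CC(C)=CCC[C@@](C)(C=C)[C@@H](CC=C(C)C)CO[Si](C)(C)C(C)(C)C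
F5 | step 5 | (3S,4R)-5-{[tert-butyl(dimethyl)silyl]oxy}-3-methyl-4-(3-methylbut-2-en-1-yl)-3-(4-methylpent-3-en-1-yl)pentan-1-ol | CC(C)=CCC[C@@](C)(CCO)[C@@H](CC=C(C)C)CO[Si](C)(C)C(C)(C)C
F6 | step 5 | (3S,4R)-5-{[tert-butyl(dimethyl)silyl]oxy}-3-methyl-4-(3-methylbut-2-en-1-yl)-3-(4-methylpent-3-en-1-yl)pentanoic acid | CC(C)=CCC[C@@](C)(CC(O)=O)[C@@H](CC=C(C)C)CO[Si](C)(C)C(C)(C)C
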